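**Retrosynthetic overview**

1. Target 35 ⇐ methyl ester 34 ⇐ allylic alcohol 31 (reductive 1,3-transposition makes the ring B exocyclic methylene) ⇐ bicyclic enal 30.
2. Ring B (formed last) is opened at two bonds: the CMe2–CH bond comes from addition of a tertiary radical (oxalate 10, ring A) to the chiral iminium ion of dioxane enal 27, and the ring then closes by enamine aldol condensation onto the ring A formyl group.
3. Ring A (formed first): Diels–Alder of in-situ 2-silyloxybutadiene with chiral butenolide 2; the lactone carbonyl becomes the CMe2–O radical precursor and the glycol becomes the formyl group.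
4. 1,2-Dioxane (formed second, on its own branch): a tertiary hydroperoxide (Shi epoxide, then H2O2 with inversion) opens a cis-β-lactone at C4 with inversion; the β-lactone comes from a ketene–aldehyde cycloaddition and the chain from a Claisen rearrangement.
5. Ring order: ring A, then the dioxane, then ring B.

Assumption: (R)-5-(hydroxymethyl)furan-2(5H)-one (2), the antipode of the common glutamic-acid-derived butenolide, is taken as purchasable.

**Route**

Step 1
Reactants: 1 methyl vinyl ketone; 2 (R)-5-(hydroxymethyl)furan-2(5H)-one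
Product: 5 (3R,3aR,7aS)-3-(hydroxymethyl)hexahydro-2-benzofuran-1,5-dione, via silyloxydiene 3 (not isolated), via silyl enol ether adduct 4 (not isolated)
Conditions: 1 (3 equiv), Me3SiOTf, Et3N, Et2O, 0 °C; decant; 2, PhMe, BHT, 150 °C (sealed); then 1 M HCl, THF, rt
Reagents that add atoms: none
Why: In-situ silyl enol ether formation followed by a thermal Diels–Alder reaction, in which the diene adds in the "para" sense (its CH2 next to C–OSi bonds to the lactone β-carbon) and anti to the hydroxymethyl group of the butenolide, so the cis ring fusion and its absolute sense come from the chiral-pool center; acid then unmasks the ketone.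

Step 2
Reactants: 5 (3R,3aR,7aS)-3-(hydroxymethyl)hexahydro-2-benzofuran-1,5-dione
Product: 6 (3R,3aR,7aS)-3-(hydroxymethyl)-5-methylidenehexahydro-2-benzofuran-1(3H)-one
Conditions: Ph3PCH3Br (2.5 equiv), KOtBu, THF, 0 °C to rt
Reagents that add atoms: methyltriphenylphosphonium bromide C[P+](c1ccccc1)(c1ccccc1)c1ccccc1.[Br-]
Why: Wittig methylenation of the ketone, which is far more reactive than the lactone; the ring-fusion carbon next to the lactone carbonyl stays cis because the cis-fused γ-lactone is the stable epimer.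

Step 3
Reactants: 6 (3R,3aR,7aS)-3-(hydroxymethyl)-5-methylidenehexahydro-2-benzofuran-1(3H)-one
Product: 7 (1R)-1-[(1R,2S)-2-(2-hydroxypropan-2-yl)-5-methylidenecyclohexyl]ethane-1,2-diol
Conditions: MeLi (6 equiv), CeCl3, THF, −78 to 0 °C; aq. NH4Cl
Reagents that add atoms: methyllithium [Li]C
Why: Double organocerium (Imamoto) addition to the lactone gives the gem-dimethyl carbinol, and the non-basic cerium reagent adds to the intermediate methyl ketone faster than it enolises it, so the adjacent ring stereocenter is not epimerised.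

Step 4
Reactants: 7 (1R)-1-[(1R,2S)-2-(2-hydroxypropan-2-yl)-5-methylidenecyclohexyl]ethane-1,2-diol
Product: 8 2-[(1S,2R)-2-[(4R)-2,2-dimethyl-1,3-dioxolan-4-yl]-4-methylidenecyclohexyl]propan-2-ol
Conditions: Me2C(OMe)2, PPTS (cat.), CH2Cl2, rt
Reagents that add atoms: 2,2-dimethoxypropane COC(C)(C)OC
Why: Acetonide formation is selective for the terminal 1,2-diol (five-membered dioxolane) and leaves the hindered tertiary alcohol free; no stereocenter is touched.

Step 5
Reactants: 8 2-[(1S,2R)-2-[(4R)-2,2-dimethyl-1,3-dioxolan-4-yl]-4-methylidenecyclohexyl]propan-2-ol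
Product: 9 methyl 2-[(1S,2R)-2-[(4R)-2,2-dimethyl-1,3-dioxolan-4-yl]-4-methylidenecyclohexyl]propan-2-yl oxalate
Conditions: ClCOCO2Me, Et3N, DMAP (cat.), CH2Cl2, 0 °C
Reagents that add atoms: methyl chlorooxoacetate COC(=O)C(=O)Cl
Why: DMAP-catalysed acylation of the tertiary alcohol installs the oxalate that later serves as the tertiary-radical precursor (Overman-type oxalate).

Step 6
Reactants: 9 methyl 2-[(1S,2R)-2-[(4R)-2,2-dimethyl-1,3-dioxolan-4-yl]-4-methylidenecyclohexyl]propan-2-yl oxalate
Product: 10 2-[(1S,2R)-2-formyl-4-methylidenecyclohexyl]propan-2-yl methyl oxalate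
Conditions: H5IO6, EtOAc, rt
Reagents that add atoms: none
Why: Periodic acid removes the terminal acetonide and cleaves the glycol in one pot (Malaprade cleavage); the chiral-pool carbon leaves as formaldehyde, and the non-basic medium does not epimerise the new α-branched aldehyde.

Step 7
Reactants: 11 methacrolein; 12 allylmagnesium bromide
Product: 13 2-methylhexa-1,5-dien-3-ol (racemic)
Conditions: Et2O, −78 °C; aq. NH4Cl
Reagents that add atoms: none
Why: Grignard 1,2-addition to the enal; the carbinol center is racemic on purpose because it is destroyed in the next step.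

Step 8
Reactants: 13 2-methylhexa-1,5-dien-3-ol (racemic); 14 ethyl vinyl ether
Product: 16 (4E)-4-methylocta-4,7-dienal, via allyl vinyl ether 15 (not isolated)
Conditions: Hg(OAc)2 (cat.), 14 as solvent, reflux; concentrate; PhMe, 140 °C (sealed)
Reagents that add atoms: none
Why: Mercury-catalysed vinyl ether exchange followed by a Claisen rearrangement through a chair transition state with the allyl substituent equatorial, which gives the (E)-trisubstituted alkene and the aldehyde directly.

Step 9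
Reactants: 16 (4E)-4-methylocta-4,7-dienal; 17 propanoyl chloride
Product: 19 (3R,4S)-3-methyl-4-[(3E)-3-methylhepta-3,6-dien-1-yl]oxetan-2-one, via methylketene 18 (not isolated)
Conditions: O-trimethylsilylquinine (10 mol %), LiClO4, iPr2NEt, CH2Cl2/Et2O, −78 °C
Reagents that add atoms: none
Why: Nelson's alkaloid/LiClO4-catalysed acyl halide–aldehyde cyclocondensation (ketene–aldehyde [2+2]) gives the cis-β-lactone and sets both centers under catalyst control (O-trimethylsilylquinidine is the pseudoenantiomeric catalyst and gives the antipode).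

Step 10
Reactants: 19 (3R,4S)-3-methyl-4-[(3E)-3-methylhepta-3,6-dien-1-yl]oxetan-2-one
Product: 20 (3R,4S)-3-methyl-4-{2-[(2S,3S)-2-methyl-3-(prop-2-en-1-yl)oxiran-2-yl]ethyl}oxetan-2-one
Conditions: ent-Shi ketone (L-fructose-derived, 1 equiv), Oxone (2KHSO5·KHSO4·K2SO4), NaHCO3, aq. Na2EDTA, MeCN, 0 °C
Reagents that add atoms: potassium peroxymonosulfate (Oxone) OOS(=O)(=O)[O-].[K+]
Why: Shi asymmetric epoxidation (chiral dioxirane, spiro transition state) attacks only the electron-rich trisubstituted alkene; the ent-ketone gives the (S,S)-epoxide, and the near-neutral buffer spares the β-lactone.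

Step 11
Reactants: 20 (3R,4S)-3-methyl-4-{2-[(2S,3S)-2-methyl-3-(prop-2-en-1-yl)oxiran-2-yl]ethyl}oxetan-2-one
Product: 21 (3R,4S)-4-[(3R,4S)-3-hydroperoxy-4-hydroxy-3-methylhept-6-en-1-yl]-3-methyloxetan-2-one
Conditions: H3PMo12O40 (5 mol %), anhydrous H2O2 in Et2O, rt
Reagents that add atoms: hydrogen peroxide OO
Why: Phosphomolybdic-acid-catalysed perhydrolysis of the epoxide (Wu's method) delivers H2O2 to the more substituted carbon with inversion, which fixes the tertiary C–OO stereocenter; the neighbouring carbinol keeps its epoxide configuration.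

Step 12
Reactants: 21 (3R,4S)-4-[(3R,4S)-3-hydroperoxy-4-hydroxy-3-methylhept-6-en-1-yl]-3-methyloxetan-2-one
Product: 23 methyl (2R)-2-[(3R,6R)-6-[(1S)-1-hydroxybut-3-en-1-yl]-6-methyl-1,2-dioxan-3-yl]propanoate, via caesium carboxylate 22 (not isolated)
Conditions: Cs2CO3 (1.1 equiv), MeCN (0.01 M), 0 °C to rt; then MeI
Reagents that add atoms: iodomethane CI
Why: Proposed new method: the hydroperoxide anion (pKa about 13, so it is formed in preference to the alkoxide) attacks C4 of the β-lactone in a 6-exo-tet SN2 alkyl–oxygen cleavage with inversion, because acyl attack would need an eight-membered perester; this sets the ring C–O center anti to the untouched α-methyl center, and the freed carboxylate is methylated in the same flask. The closest known reactions are C4 opening of β-lactones by soft heteroatom nucleophiles (Vederas) and intramolecular alkylation of hydroperoxides by sulfonates (Dussault).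

Step 13
Reactants: 23 methyl (2R)-2-[(3R,6R)-6-[(1S)-1-hydroxybut-3-en-1-yl]-6-methyl-1,2-dioxan-3-yl]propanoate
Product: 24 methyl (2R)-2-[(3R,6R)-6-methyl-6-[(1S)-1-(phenoxycarbonothioyloxy)but-3-en-1-yl]-1,2-dioxan-3-yl]propanoate
Conditions: PhOC(S)Cl, pyridine, DMAP, CH2Cl2, rt
Reagents that add atoms: O-phenyl chlorothionoformate S=C(Cl)Oc1ccccc1
Why: Thioacylation of the secondary alcohol gives the Barton–McCombie precursor under non-basic conditions that leave the β-peroxy ester alone.

Step 14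
Reactants: 24 methyl (2R)-2-[(3R,6R)-6-methyl-6-[(1S)-1-(phenoxycarbonothioyloxy)but-3-en-1-yl]-1,2-dioxan-3-yl]propanoate
Product: 25 methyl (2R)-2-[(3R,6S)-6-(but-3-en-1-yl)-6-methyl-1,2-dioxan-3-yl]propanoate
Conditions: Bu3SnH (1 M), PhSeSePh (10 mol %), AIBN, PhH, 80 °C
Reagents that add atoms: none
Why: Barton–McCombie deoxygenation in which catalytic PhSeH (Crich) transfers hydrogen to the carbon radical next to the peroxide (about 10^9 M−1 s−1) faster than that radical can close to an epoxide by attack on the O–O bond; no stereocenter changes (the ring descriptor goes from 6R to 6S by priority only).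

Step 15
Reactants: 25 methyl (2R)-2-[(3R,6S)-6-(but-3-en-1-yl)-6-methyl-1,2-dioxan-3-yl]propanoate; 26 (E)-but-2-enal
Product: 27 methyl (2R)-2-[(3R,6S)-6-methyl-6-[(3E)-5-oxopent-3-en-1-yl]-1,2-dioxan-3-yl]propanoate
Conditions: 26 (5 equiv), second-generation Hoveyda–Grubbs catalyst RuCl2(H2IMes)(=CH-C6H4-2-OiPr) (5 mol %), CH2Cl2, 40 °C
Reagents that add atoms: none
Why: Olefin cross-metathesis of the terminal alkene with excess crotonaldehyde gives the (E)-enal with loss of propene; dialkyl peroxides are inert to the ruthenium alkylidene.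

Step 16
Reactants: 10 2-[(1S,2R)-2-formyl-4-methylidenecyclohexyl]propan-2-yl methyl oxalate; 27 methyl (2R)-2-[(3R,6S)-6-methyl-6-[(3E)-5-oxopent-3-en-1-yl]-1,2-dioxan-3-yl]propanoate
Product: 30 methyl (2R)-2-[(3R,6S)-6-{2-[(2S,4aS,8aS)-3-formyl-1,1-dimethyl-6-methylidene-1,2,4a,5,6,7,8,8a-octahydronaphthalen-2-yl]ethyl}-6-methyl-1,2-dioxan-3-yl]propanoate, via caesium oxalate 28 (not isolated), via dialdehyde 29 (not isolated)
Conditions: 10 (1.3 equiv), CsOH·H2O (1.3 equiv), THF/H2O, 0 °C, 10 min, concentrate; then 27, (S)-2-{bis[3,5-bis(trifluoromethyl)phenyl](trimethylsilyloxy)methyl}pyrrolidine (20 mol %), CF3CO2H (20 mol %), 4CzIPN (2 mol %), MeCN, 450 nm LEDs, 20 °C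
Reagents that add atoms: none
Why: Proposed new method: the excited photocatalyst oxidises the caesium oxalate, which loses two CO2 to give the tertiary radical (photoredox oxalate Giese chemistry of Overman and MacMillan); this nucleophilic radical adds to the β-carbon of the (E,E)-iminium ion of 27 on the face opposite the bulky C2 group of the (S)-amine (organocatalytic radical conjugate addition to enals of the Melchiorre type), which sets the side-chain-bearing ring B stereocenter by catalyst control where ring-based control would favour its epimer; the reduced photocatalyst then converts the α-iminyl radical cation into the enamine, which closes ring B on the neighbouring formyl group and dehydrates (amine-catalysed Michael/aldol-condensation logic). The quaternary carbon, two C–C bonds and ring B form in one flask, and the ring-fusion centers survive because the α-branched aldehyde forms an enamine with this hindered amine only slowly.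

Step 17
Reactants: 30 methyl (2R)-2-[(3R,6S)-6-{2-[(2S,4aS,8aS)-3-formyl-1,1-dimethyl-6-methylidene-1,2,4a,5,6,7,8,8a-octahydronaphthalen-2-yl]ethyl}-6-methyl-1,2-dioxan-3-yl]propanoate
Product: 31 methyl (2R)-2-[(3R,6S)-6-{2-[(2S,4aS,8aS)-3-(hydroxymethyl)-1,1-dimethyl-6-methylidene-1,2,4a,5,6,7,8,8a-octahydronaphthalen-2-yl]ethyl}-6-methyl-1,2-dioxan-3-yl]propanoate
Conditions: NaBH4, CeCl3·7H2O, MeOH, −20 °C
Reagents that add atoms: none
Why: Luche 1,2-reduction of the enal; borohydride touches neither the ester nor the dialkyl peroxide.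

Step 18
Reactants: 31 methyl (2R)-2-[(3R,6S)-6-{2-[(2S,4aS,8aS)-3-(hydroxymethyl)-1,1-dimethyl-6-methylidene-1,2,4a,5,6,7,8,8a-octahydronaphthalen-2-yl]ethyl}-6-methyl-1,2-dioxan-3-yl]propanoate
Product: 34 methyl (2R)-2-[(3R,6S)-6-{2-[(2R,4aS,8aS)-1,1-dimethyl-3,6-dimethylidenedecahydronaphthalen-2-yl]ethyl}-6-methyl-1,2-dioxan-3-yl]propanoate, via sulfonylhydrazine 32 (not isolated), via allylic diazene 33 (not isolated)
Conditions: PPh3, DEAD, then 31 and 2-O2NC6H4SO2NHNH2, N-methylmorpholine, −30 °C to rt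
Reagents that add atoms: none
Why: Myers reductive 1,3-transposition: Mitsunobu displacement by the sulfonylhydrazide, loss of sulfinic acid and a retro-ene loss of N2 deliver hydrogen to the ring CH and move the double bond to the exocyclic position; the phosphine is bound as the betaine before the peroxide is added, and no stereocenter is involved (the ring descriptor changes from 2S to 2R by priority only).

Step 19
Reactants: 34 methyl (2R)-2-[(3R,6S)-6-{2-[(2R,4aS,8aS)-1,1-dimethyl-3,6-dimethylidenedecahydronaphthalen-2-yl]ethyl}-6-methyl-1,2-dioxan-3-yl]propanoate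
Product: 35 (2R)-2-[(3R,6S)-6-{2-[(2R,4aS,8aS)-1,1-dimethyl-3,6-dimethylidenedecahydronaphthalen-2-yl]ethyl}-6-methyl-1,2-dioxan-3-yl]propanoic acid
Conditions: LiOH, THF/H2O, 0 °C to rt; then aq. HCl to pH 3
Reagents that add atoms: lithium hydroxide [Li+].[OH-]
Why: Saponification of the methyl ester under mild conditions, as used for other 1,2-dioxane propanoates, gives the acid without opening the peroxide or epimerising the α-center.

**Compound list**

1 | methyl vinyl ketone | CC(=O)C=C | starting material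
2 | (R)-5-(hydroxymethyl)furan-2(5H)-one | O=C1C=C[C@H](CO)O1 | starting material
3 | 2-(trimethylsilyloxy)buta-1,3-diene | C=CC(=C)O[Si](C)(C)C | intermediate
4 | (3R,3aR,7aS)-3-(hydroxymethyl)-5-(trimethylsilyloxy)-3a,4,7,7a-tetrahydro-2-benzofuran-1(3H)-one | O=C1[C@H]2CC=C(O[Si](C)(C)C)C[C@H]2[C@H](CO)O1 | intermediate
5 | (3R,3aR,7aS)-3-(hydroxymethyl)hexahydro-2-benzofuran-1,5-dione | O=C1[C@H]2CCC(=O)C[C@H]2[C@H](CO)O1 | intermediate
6 | (3R,3aR,7aS)-3-(hydroxymethyl)-5-methylidenehexahydro-2-benzofuran-1(3H)-one | O=C1[C@H]2CCC(=C)C[C@H]2[C@H](CO)O1 | intermediate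
7 | (1R)-1-[(1R,2S)-2-(2-hydroxypropan-2-yl)-5-methylidenecyclohexyl]ethane-1,2-diol | C=C1CC[C@H](C(C)(C)O)[C@@H](C1)[C@@H](O)CO | intermediate
8 | 2-[(1S,2R)-2-[(4R)-2,2-dimethyl-1,3-dioxolan-4-yl]-4-methylidenecyclohexyl]propan-2-ol | C=C1CC[C@H](C(C)(C)O)[C@@H](C1)[C@@H]1COC(C)(C)O1 | intermediate
9 | methyl 2-[(1S,2R)-2-[(4R)-2,2-dimethyl-1,3-dioxolan-4-yl]-4-methylidenecyclohexyl]propan-2-yl oxalate | C=C1CC[C@H](C(C)(C)OC(=O)C(=O)OC)[C@@H](C1)[C@@H]1COC(C)(C)O1 | intermediate
10 | 2-[(1S,2R)-2-formyl-4-methylidenecyclohexyl]propan-2-yl methyl oxalate | C=C1CC[C@H](C(C)(C)OC(=O)C(=O)OC)[C@@H](C1)C=O | intermediate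
11 | methacrolein | CC(=C)C=O | starting material
12 | allylmagnesium bromide | C=CC[Mg]Br | starting material
13 | 2-methylhexa-1,5-dien-3-ol (racemic) | C=CCC(O)C(C)=C | intermediate
14 | ethyl vinyl ether | C=COCC | starting material
15 | 3-(ethenyloxy)-2-methylhexa-1,5-diene | C=CCC(OC=C)C(C)=C | intermediate
16 | (4E)-4-methylocta-4,7-dienal | O=CCC/C(C)=C/CC=C | intermediate
17 | propanoyl chloride | CCC(=O)Cl | starting material
18 | methylketene | CC=C=O | intermediate
19 | (3R,4S)-3-methyl-4-[(3E)-3-methylhepta-3,6-dien-1-yl]oxetan-2-one | O=C1O[C@@H](CC/C(C)=C/CC=C)[C@H]1C | intermediate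
20 | (3R,4S)-3-methyl-4-{2-[(2S,3S)-2-methyl-3-(prop-2-en-1-yl)oxiran-2-yl]ethyl}oxetan-2-one | O=C1O[C@@H](CC[C@]2(C)O[C@H]2CC=C)[C@H]1C | intermediate
21 | (3R,4S)-4-[(3R,4S)-3-hydroperoxy-4-hydroxy-3-methylhept-6-en-1-yl]-3-methyloxetan-2-one | O=C1O[C@@H](CC[C@@](C)(OO)[C@@H](O)CC=C)[C@H]1C | intermediate
22 | caesium (2R)-2-[(3R,6R)-6-[(1S)-1-hydroxybut-3-en-1-yl]-6-methyl-1,2-dioxan-3-yl]propanoate | C=CC[C@H](O)[C@@]1(C)CC[C@H]([C@@H](C)C(=O)[O-])OO1.[Cs+] | intermediate
23 | methyl (2R)-2-[(3R,6R)-6-[(1S)-1-hydroxybut-3-en-1-yl]-6-methyl-1,2-dioxan-3-yl]propanoate | C=CC[C@H](O)[C@@]1(C)CC[C@H]([C@@H](C)C(=O)OC)OO1 | intermediate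
24 | methyl (2R)-2-[(3R,6R)-6-methyl-6-[(1S)-1-(phenoxycarbonothioyloxy)but-3-en-1-yl]-1,2-dioxan-3-yl]propanoate | C=CC[C@H](OC(=S)Oc1ccccc1)[C@@]1(C)CC[C@H]([C@@H](C)C(=O)OC)OO1 | intermediate
25 | methyl (2R)-2-[(3R,6S)-6-(but-3-en-1-yl)-6-methyl-1,2-dioxan-3-yl]propanoate | C=CCC[C@@]1(C)CC[C@H]([C@@H](C)C(=O)OC)OO1 | intermediate
26 | (E)-but-2-enal (crotonaldehyde) | C/C=C/C=O | starting material
27 | methyl (2R)-2-[(3R,6S)-6-methyl-6-[(3E)-5-oxopent-3-en-1-yl]-1,2-dioxan-3-yl]propanoate | O=C/C=C/CC[C@@]1(C)CC[C@H]([C@@H](C)C(=O)OC)OO1 | intermediate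
28 | caesium 2-[(1S,2R)-2-formyl-4-methylidenecyclohexyl]propan-2-yl oxalate | C=C1CC[C@H](C(C)(C)OC(=O)C(=O)[O-])[C@@H](C1)C=O.[Cs+] | intermediate
29 | methyl (2R)-2-[(3R,6S)-6-[(3R)-4-[(1S,2R)-2-formyl-4-methylidenecyclohexyl]-4-methyl-3-(2-oxoethyl)pentyl]-6-methyl-1,2-dioxan-3-yl]propanoate | C=C1CC[C@H](C(C)(C)[C@@H](CC=O)CC[C@@]2(C)CC[C@H]([C@@H](C)C(=O)OC)OO2)[C@@H](C1)C=O | intermediate
30 | methyl (2R)-2-[(3R,6S)-6-{2-[(2S,4aS,8aS)-3-formyl-1,1-dimethyl-6-methylidene-1,2,4a,5,6,7,8,8a-octahydronaphthalen-2-yl]ethyl}-6-methyl-1,2-dioxan-3-yl]propanoate | C=C1CC[C@H]2[C@@H](C1)C=C(C=O)[C@@H](CC[C@@]1(C)CC[C@H]([C@@H](C)C(=O)OC)OO1)C2(C)C | intermediate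
31 | methyl (2R)-2-[(3R,6S)-6-{2-[(2S,4aS,8aS)-3-(hydroxymethyl)-1,1-dimethyl-6-methylidene-1,2,4a,5,6,7,8,8a-octahydronaphthalen-2-yl]ethyl}-6-methyl-1,2-dioxan-3-yl]propanoate | C=C1CC[C@H]2[C@@H](C1)C=C(CO)[C@@H](CC[C@@]1(C)CC[C@H]([C@@H](C)C(=O)OC)OO1)C2(C)C | intermediate
32 | N-allylated 2-nitrobenzenesulfonylhydrazine derived from 31 (CH2OH replaced by CH2N(NH2)SO2C6H4-2-NO2) | C=C1CC[C@H]2[C@@H](C1)C=C(CN(N)S(=O)(=O)c1ccccc1[N+](=O)[O-])[C@@H](CC[C@@]1(C)CC[C@H]([C@@H](C)C(=O)OC)OO1)C2(C)C | intermediate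
33 | allylic diazene derived from 32 (CH2N=NH) | C=C1CC[C@H]2[C@@H](C1)C=C(CN=N)[C@@H](CC[C@@]1(C)CC[C@H]([C@@H](C)C(=O)OC)OO1)C2(C)C | intermediate
34 | methyl (2R)-2-[(3R,6S)-6-{2-[(2R,4aS,8aS)-1,1-dimethyl-3,6-dimethylidenedecahydronaphthalen-2-yl]ethyl}-6-methyl-1,2-dioxan-3-yl]propanoate | C=C1CC[C@H]2[C@@H](C1)CC(=C)[C@@H](CC[C@@]1(C)CC[C@H]([C@@H](C)C(=O)OC)OO1)C2(C)C | intermediate
35 | (2R)-2-[(3R,6S)-6-{2-[(2R,4aS,8aS)-1,1-dimethyl-3,6-dimethylidenedecahydronaphthalen-2-yl]ethyl}-6-methyl-1,2-dioxan-3-yl]propanoic acid | C=C1CC[C@H]2[C@@H](C1)CC(=C)[C@@H](CC[C@@]1(C)CC[C@H]([C@@H](C)C(=O)O)OO1)C2(C)C | target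

**Step count and risks**

Total steps: 19 (ring A branch 6, dioxane branch 9, union and endgame 4). Longest linear sequence: 13 (steps 7 to 19).

Most likely to fail, first: step 16. The hindered tertiary radical may add to the iminium ion slowly or reversibly, or the catalyst may not control the new ring B center. In that case the same bond is made under chelate (auxiliary) control. Alkene 25 undergoes cross-metathesis (same ruthenium catalyst) with (S)-3-acryloyl-4-(diphenylmethyl)oxazolidin-2-one to give the (E)-enoyl imide F1. The radical from 10 (saponified in situ to 28; 4CzIPN, blue light) is added in the presence of Yb(OTf)3, where the s-cis chelate exposes the same alkene face as the iminium ion (Sibi-type addition), and the ytterbium enolate closes ring B on the formyl group to give the β-hydroxy imide F2. Burgess dehydration gives the unsaturated imide F3, and NaBH4 in THF/H2O removes the auxiliary reductively to give allylic alcohol 31, where the route resumes.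

Second: step 12. The hydroperoxide may attack the lactone carbonyl or oligomerise instead of opening the β-lactone at C4. In that case the roles of nucleophile and electrophile are exchanged. Lactone 19 is methanolysed (K2CO3, MeOH, 0 °C) to the syn-hydroxy ester F4, which is converted into the triflate F5 (Tf2O, 2,6-lutidine, −78 °C) and displaced with anhydrous H2O2 without base (SN2, inversion) to give the anti-hydroperoxy ester F6. Shi epoxidation as in step 10 gives the epoxy hydroperoxide F7, whose secondary OOH group opens the epoxide at the tertiary carbon (6-exo, camphorsulfonic acid cat., inversion) to give 23 directly.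

Third: step 14. The carbon radical next to the peroxide may still collapse to an epoxide with O–O cleavage. In that case the hydroxyl group is never introduced. Lactone 19 is treated under Isayama–Mukaiyama conditions (Co(thd)2, O2, Et3SiH), so that hydrogen-atom transfer to the trisubstituted alkene and O2 trapping give the tertiary triethylsilyl peroxide F8 as both epimers at the peroxide carbon. Bu4NF/AcOH frees the hydroperoxide F9, and the conditions of step 12 close the dioxane through the caesium carboxylate F10 and methylate it. Ester 25 is then separated by chromatography from its (6R) epimer F11; half of the material is lost, but steps 10, 11, 13 and 14 are skipped.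

**Further compounds**

F1 | step 16 | methyl (2R)-2-[(3R,6S)-6-methyl-6-{(3E)-5-oxo-5-[(4S)-4-(diphenylmethyl)-2-oxo-1,3-oxazolidin-3-yl]pent-3-en-1-yl}-1,2-dioxan-3-yl]propanoate | O=C(/C=C/CC[C@@]1(C)CC[C@H]([C@@H](C)C(=O)OC)OO1)N1C(=O)OC[C@@H]1C(c1ccccc1)c1ccccc1
F2 | step 16 | β-hydroxy imide: ring B closed with a 4-hydroxy group and a 3-acyl oxazolidinone (mixture at the two new carbinol and acyl-bearing centers) | C=C1CC[C@H]2[C@@H](C1)C(O)C(C(=O)N1C(=O)OC[C@@H]1C(c1ccccc1)c1ccccc1)[C@@H](CC[C@@]1(C)CC[C@H]([C@@H](C)C(=O)OC)OO1)C2(C)C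
F3 | step 16 | unsaturated imide: the 3-formyl group of 30 replaced by the (4S)-4-(diphenylmethyl)-2-oxo-1,3-oxazolidine-3-carbonyl group | C=C1CC[C@H]2[C@@H](C1)C=C(C(=O)N1C(=O)OC[C@@H]1C(c1ccccc1)c1ccccc1)[C@@H](CC[C@@]1(C)CC[C@H]([C@@H](C)C(=O)OC)OO1)C2(C)C
F4 | step 12 | methyl (2R,3S,6E)-3-hydroxy-2,6-dimethyldeca-6,9-dienoate | COC(=O)[C@H](C)[C@@H](O)CC/C(C)=C/CC=C
F5 | step 12 | methyl (2R,3S,6E)-2,6-dimethyl-3-(trifluoromethanesulfonyloxy)deca-6,9-dienoate | COC(=O)[C@H](C)[C@@H](OS(=O)(=O)C(F)(F)F)CC/C(C)=C/CC=C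
F6 | step 12 | methyl (2R,3R,6E)-3-hydroperoxy-2,6-dimethyldeca-6,9-dienoate | COC(=O)[C@H](C)[C@H](OO)CC/C(C)=C/CC=C
F7 | step 12 | methyl (2R,3R)-3-hydroperoxy-2-methyl-5-[(2S,3S)-2-methyl-3-(prop-2-en-1-yl)oxiran-2-yl]pentanoate | COC(=O)[C@H](C)[C@H](OO)CC[C@]1(C)O[C@H]1CC=C
F8 | step 14 | (3R,4S)-3-methyl-4-[3-methyl-3-(triethylsilylperoxy)hept-6-en-1-yl]oxetan-2-one (both epimers at the peroxide carbon) | O=C1O[C@@H](CCC(C)(OO[Si](CC)(CC)CC)CCC=C)[C@H]1C
F9 | step 14 | (3R,4S)-4-(3-hydroperoxy-3-methylhept-6-en-1-yl)-3-methyloxetan-2-one (both epimers at the peroxide carbon) | O=C1O[C@@H](CCC(C)(OO)CCC=C)[C@H]1C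
F10 | step 14 | caesium (2R)-2-[(3R)-6-(but-3-en-1-yl)-6-methyl-1,2-dioxan-3-yl]propanoate (both epimers at C6) | C=CCCC1(C)CC[C@H]([C@@H](C)C(=O)[O-])OO1.[Cs+]
F11 | step 14 | methyl (2R)-2-[(3R,6R)-6-(but-3-en-1-yl)-6-methyl-1,2-dioxan-3-yl]propanoate | C=CCC[C@]1(C)CC[C@H]([C@@H](C)C(=O)OC)OO1
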